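**Retrosynthetic overview**
- The C8 prenyl group of the target comes from O5 of a (2S)-5-prenyloxy-7-(methoxymethoxy)-6-methyl-4'-methoxyflavanone by a tandem Claisen–Cope shift (C6 is blocked by methyl), followed by MOM removal.
- That flavanone is disconnected at the O1–C2 bond: a catalytic enantioselective 6-endo oxa-Michael closure of a 2'-hydroxychalcone forms ring C and sets the only stereocentre. The methyl-flanked ortho oxygen carries the prenyl group, so only the other oxygen can close, which fixes the 6-methyl/8-prenyl pattern.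
- The chalcone comes from a Claisen–Schmidt condensation of 4-methoxybenzaldehyde with a 6-hydroxy-4-(methoxymethoxy)-3-methyl-2-prenyloxyacetophenone.
- That acetophenone comes from 3-methylphloroacetophenone by bis-MOM protection (the chelated, methyl-flanked OH stays free), O-prenylation of that OH, and selective removal of the MOM group ortho to the ketone.
- Ring order: rings A and B are bought as arenes; ring C is the only ring formed, in the C–O step.

Assumption: 1-(2,4,6-trihydroxy-3-methylphenyl)ethan-1-one (3-methylphloroacetophenone) is taken as a purchasable catalogue compound.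

Catalyst used in step 5 (not a numbered compound; one enantiomer, its stereocentre left unspecified in the SMILES): 1-[3,5-bis(trifluoromethyl)phenyl]-3-(3,3-dimethyl-1-{[tris(4-methoxyphenyl)-λ5-phosphanylidene]amino}butan-2-yl)thiourea, SMILES CC(C)(C)C(CN=P(c1ccc(OC)cc1)(c1ccc(OC)cc1)c1ccc(OC)cc1)NC(=S)Nc1cc(C(F)(F)F)cc(C(F)(F)F)c1.

**Route**

Step 1
Reactants: 1 1-(2,4,6-trihydroxy-3-methylphenyl)ethan-1-one
Product: 3 1-[2-hydroxy-4,6-bis(methoxymethoxy)-3-methylphenyl]ethan-1-one, via mono-MOM ether 2 (not isolated)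
Conditions: MOMCl (2.2 equiv), iPr2NEt (3 equiv), CH2Cl2, 0 °C to rt
Reagents that add atoms: chloromethyl methyl ether (MOMCl), COCCl
Why: Williamson-type MOM protection in which the para-OH reacts first (2) and then the more acidic, less hindered ortho-OH next to C5–H, while the ortho-OH flanked by the methyl group is buttressed into the hydrogen bond with the ketone and stays free, which fixes the regiochemical tag for the rest of the route.

Step 2
Reactants: 3 1-[2-hydroxy-4,6-bis(methoxymethoxy)-3-methylphenyl]ethan-1-one; 4 1-bromo-3-methylbut-2-ene (prenyl bromide)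
Product: 5 1-[4,6-bis(methoxymethoxy)-3-methyl-2-(3-methylbut-2-en-1-yloxy)phenyl]ethan-1-one
Conditions: K2CO3 (2 equiv), n-Bu4NI (cat.), DMF, 45 °C
Reagents that add atoms: none
Why: Williamson etherification of the single free phenol in a polar aprotic medium, where O-alkylation of the phenoxide beats dearomatising C-alkylation and the MOM acetals are inert to base.

Step 3
Reactants: 5 1-[4,6-bis(methoxymethoxy)-3-methyl-2-(3-methylbut-2-en-1-yloxy)phenyl]ethan-1-one
Product: 6 1-[6-hydroxy-4-(methoxymethoxy)-3-methyl-2-(3-methylbut-2-en-1-yloxy)phenyl]ethan-1-one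
Conditions: HCl (0.5 M), MeOH–THF, 0 to 20 °C, stopped at mono-cleavage
Reagents that add atoms: none
Why: Acid-catalysed acetal methanolysis in which the MOM group ortho to the ketone is cleaved much faster than the para one (carbonyl-assisted, giving a chelated phenol), so stopping at mono-cleavage frees only the oxygen that will become O1 while the para-MOM ether and the prenyl ether survive the cold dilute acid.

Step 4
Reactants: 6 1-[6-hydroxy-4-(methoxymethoxy)-3-methyl-2-(3-methylbut-2-en-1-yloxy)phenyl]ethan-1-one; 7 4-methoxybenzaldehyde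
Product: 9 (E)-1-[6-hydroxy-4-(methoxymethoxy)-3-methyl-2-(3-methylbut-2-en-1-yloxy)phenyl]-3-(4-methoxyphenyl)prop-2-en-1-one, via aldol adduct 8 (not isolated)
Conditions: KOH (50 % aq., 10 equiv), EtOH, 0 °C to rt, 24–48 h; cold AcOH to pH 6
Reagents that add atoms: none
Why: Claisen–Schmidt aldol condensation in which the masked para-oxygen lets the enolate form readily, the aldol adduct 8 dehydrates by E1cB to the conjugated E-enone, and the strongly basic medium holds the product as its open phenoxide so the chalcone is recovered on cold neutralisation.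

Step 5
Reactants: 9 (E)-1-[6-hydroxy-4-(methoxymethoxy)-3-methyl-2-(3-methylbut-2-en-1-yloxy)phenyl]-3-(4-methoxyphenyl)prop-2-en-1-one
Product: 10 (2S)-7-(methoxymethoxy)-2-(4-methoxyphenyl)-6-methyl-5-(3-methylbut-2-en-1-yloxy)-2,3-dihydro-4H-chromen-4-one
Conditions: 1-[3,5-bis(trifluoromethyl)phenyl]-3-(3,3-dimethyl-1-{[tris(4-methoxyphenyl)-λ5-phosphanylidene]amino}butan-2-yl)thiourea (10 mol %; the enantiomer that gives (2S)-10), toluene (0.05 M), −20 °C; AcOH quench at full conversion
Reagents that add atoms: none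
Why: Proposed new method: the superbasic iminophosphorane deprotonates the only free phenol of 9 to a tight chiral ion pair while the thiourea N–H pair binds the enone carbonyl, so the phenoxide adds 6-endo to the Si face of Cβ of the s-cis enone and sets C2 as S under kinetic control (the enantiomer of the tert-leucine-derived catalyst that shows this facial sense is chosen by a model cyclisation); the 6'-prenyloxy group twists the aryl ketone toward the reactive conformer and makes the 5-alkoxyflavanone the thermodynamic sink, and low temperature plus the acid quench limit E1cB reversal; the closest known reaction types are iminophosphorane-catalysed intramolecular oxa-Michael additions of alcohols to unsaturated esters and amides and thiourea-catalysed cyclisations of 2'-hydroxychalcones that carry an activating α-carboxylate, whereas a high-ee cyclisation of an unactivated, electron-rich 2'-hydroxychalcone is not known.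

Step 6
Reactants: 10 (2S)-7-(methoxymethoxy)-2-(4-methoxyphenyl)-6-methyl-5-(3-methylbut-2-en-1-yloxy)-2,3-dihydro-4H-chromen-4-one
Product: 14 (2S)-5,7-dihydroxy-2-(4-methoxyphenyl)-6-methyl-8-(3-methylbut-2-en-1-yl)-2,3-dihydro-4H-chromen-4-one, via ortho-dienone 11 (not isolated), via para-dienone 12 (not isolated), via MOM ether 13 (not isolated)
Conditions: Eu(fod)3 (10 mol %; fod = 6,6,7,7,8,8,8-heptafluoro-2,2-dimethyloctane-3,5-dionate), CHCl3, 60 °C; then MeOH, HCl (1.5 M), 40 °C
Reagents that add atoms: none
Why: Lewis-acid-accelerated aromatic Claisen rearrangement to the methyl-blocked ortho carbon (11), Cope shift of the 1,1-dimethylallyl group to C8 (12) and enolisation give the normal prenyl group at the only free ring position with net double allylic inversion, then acetal methanolysis removes the MOM group; C2 is not involved and neither the mild Lewis acid nor the dilute acid opens the pyranone ring, so the 2S centre is kept.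

**Compound list**
1 | 1-(2,4,6-trihydroxy-3-methylphenyl)ethan-1-one | CC(=O)c1c(O)cc(O)c(C)c1O | starting material
2 | 1-[2,6-dihydroxy-4-(methoxymethoxy)-3-methylphenyl]ethan-1-one | CC(=O)c1c(O)cc(OCOC)c(C)c1O | intermediate
3 | 1-[2-hydroxy-4,6-bis(methoxymethoxy)-3-methylphenyl]ethan-1-one | CC(=O)c1c(OCOC)cc(OCOC)c(C)c1O | intermediate
4 | 1-bromo-3-methylbut-2-ene (prenyl bromide) | CC(C)=CCBr | starting material
5 | 1-[4,6-bis(methoxymethoxy)-3-methyl-2-(3-methylbut-2-en-1-yloxy)phenyl]ethan-1-one | CC(=O)c1c(OCOC)cc(OCOC)c(C)c1OCC=C(C)C | intermediate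
6 | 1-[6-hydroxy-4-(methoxymethoxy)-3-methyl-2-(3-methylbut-2-en-1-yloxy)phenyl]ethan-1-one | CC(=O)c1c(O)cc(OCOC)c(C)c1OCC=C(C)C | intermediate
7 | 4-methoxybenzaldehyde | COc1ccc(C=O)cc1 | starting material
8 | 3-hydroxy-1-[6-hydroxy-4-(methoxymethoxy)-3-methyl-2-(3-methylbut-2-en-1-yloxy)phenyl]-3-(4-methoxyphenyl)propan-1-one (racemic aldol adduct) | COc1ccc(C(O)CC(=O)c2c(O)cc(OCOC)c(C)c2OCC=C(C)C)cc1 | intermediate
9 | (E)-1-[6-hydroxy-4-(methoxymethoxy)-3-methyl-2-(3-methylbut-2-en-1-yloxy)phenyl]-3-(4-methoxyphenyl)prop-2-en-1-one | COc1ccc(/C=C/C(=O)c2c(O)cc(OCOC)c(C)c2OCC=C(C)C)cc1 | intermediate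
10 | (2S)-7-(methoxymethoxy)-2-(4-methoxyphenyl)-6-methyl-5-(3-methylbut-2-en-1-yloxy)-2,3-dihydro-4H-chromen-4-one | COc1ccc([C@@H]2CC(=O)c3c(OCC=C(C)C)c(C)c(OCOC)cc3O2)cc1 | intermediate
11 | (2S)-7-(methoxymethoxy)-2-(4-methoxyphenyl)-6-methyl-6-(2-methylbut-3-en-2-yl)-2,3-dihydro-4H-chromene-4,5(6H)-dione (C6 epimers) | COc1ccc([C@@H]2CC(=O)C3=C(O2)C=C(OCOC)C(C)(C(C)(C)C=C)C3=O)cc1 | intermediate
12 | (2S)-7-(methoxymethoxy)-2-(4-methoxyphenyl)-6-methyl-8-(3-methylbut-2-en-1-yl)-2,3-dihydro-4H-chromene-4,5(8H)-dione (C8 epimers) | COc1ccc([C@@H]2CC(=O)C3=C(O2)C(CC=C(C)C)C(OCOC)=C(C)C3=O)cc1 | intermediate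
13 | (2S)-5-hydroxy-7-(methoxymethoxy)-2-(4-methoxyphenyl)-6-methyl-8-(3-methylbut-2-en-1-yl)-2,3-dihydro-4H-chromen-4-one | COc1ccc([C@@H]2CC(=O)c3c(O)c(C)c(OCOC)c(CC=C(C)C)c3O2)cc1 | intermediate
14 | (2S)-5,7-dihydroxy-2-(4-methoxyphenyl)-6-methyl-8-(3-methylbut-2-en-1-yl)-2,3-dihydro-4H-chromen-4-one | COc1ccc([C@@H]2CC(=O)c3c(O)c(C)c(O)c(CC=C(C)C)c3O2)cc1 | target

**Step count**
Total: 6 steps. Longest linear sequence: 6 steps (1 → 3 → 5 → 6 → 9 → 10 → 14).

**Three steps most likely to fail**

Step 5 (proposed new method). The risks are low enantioselectivity, slow turnover on this electron-rich enone, and erosion of ee by reversible ring opening. The fallback uses known chemistry, sets out from 9 and comes back at 10. Compound 9 is cyclised without stereocontrol (NaOAc, EtOH, reflux) to racemic 7-(methoxymethoxy)-2-(4-methoxyphenyl)-6-methyl-5-(3-methylbut-2-en-1-yloxy)-2,3-dihydro-4H-chromen-4-one F4. The racemate is then resolved kinetically by asymmetric transfer hydrogenation with RuCl(p-cymene)[(1R,2R)-TsNCH(Ph)CH(Ph)NH2] (1–2 mol %) and HCO2H/Et3N at rt to about 55 % conversion; the (R,R) catalyst is expected to be the one matched to the 2R ketone, and its antipode is used otherwise. The 2R enantiomer is reduced to (2R,4R)-7-(methoxymethoxy)-2-(4-methoxyphenyl)-6-methyl-5-(3-methylbut-2-en-1-yloxy)-3,4-dihydro-2H-chromen-4-ol F5, and the unreacted 2S ketone is recovered as 10 (at most 50 %); the prenyl olefin is not reduced.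

Step 6. The risks are fragmentation of the blocked ortho-dienone to the de-prenylated phenol instead of the Cope shift, partial racemisation on warming with the Lewis acid, and acid-induced chroman formation between the 7-OH and the new prenyl group. The fallback sets out from 10 and comes back at 14. p-TsOH·H2O in MeOH at 50 °C removes the MOM group and cleaves the allylic aryl ether, giving (2S)-5,7-dihydroxy-2-(4-methoxyphenyl)-6-methyl-2,3-dihydro-4H-chromen-4-one F6. Its only free ring position, C8, is then prenylated by Friedel–Crafts alkylation with 2-methylbut-3-en-2-ol and BF3·OEt2 in dioxane at rt to give 14; the yield is expected to be modest but the regiochemistry is unambiguous.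

Step 1. The risk is co-formation of the regioisomeric bis-MOM ether with the free OH next to C5–H, which would invert the tag; the identity of 3 should be confirmed by NOE before going on. The fallback sets out from 1 and comes back at 6, bypassing 3 and 5. It replaces the MOMCl differentiation by steric differentiation with a bulky silyl chloride. TBSCl (2.2 equiv) and imidazole in DMF silylate the para-OH and the unhindered ortho-OH to give 1-[4,6-bis(tert-butyldimethylsilyloxy)-2-hydroxy-3-methylphenyl]ethan-1-one F1. A neutral Mitsunobu etherification with 3-methylbut-2-en-1-ol (PPh3, DIAD, THF) gives 1-[4,6-bis(tert-butyldimethylsilyloxy)-3-methyl-2-(3-methylbut-2-en-1-yloxy)phenyl]ethan-1-one F2. n-Bu4NF/AcOH in THF gives 1-[4,6-dihydroxy-3-methyl-2-(3-methylbut-2-en-1-yloxy)phenyl]ethan-1-one F3. MOMCl (1.05 equiv) and iPr2NEt at 0 °C then protect the non-chelated para-OH selectively to give 6.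

**Further compounds**
F1 | step 1 | 1-[4,6-bis(tert-butyldimethylsilyloxy)-2-hydroxy-3-methylphenyl]ethan-1-one | CC(=O)c1c(O[Si](C)(C)C(C)(C)C)cc(O[Si](C)(C)C(C)(C)C)c(C)c1O
F2 | step 1 | 1-[4,6-bis(tert-butyldimethylsilyloxy)-3-methyl-2-(3-methylbut-2-en-1-yloxy)phenyl]ethan-1-one | CC(=O)c1c(O[Si](C)(C)C(C)(C)C)cc(O[Si](C)(C)C(C)(C)C)c(C)c1OCC=C(C)C
F3 | step 1 | 1-[4,6-dihydroxy-3-methyl-2-(3-methylbut-2-en-1-yloxy)phenyl]ethan-1-one | CC(=O)c1c(O)cc(O)c(C)c1OCC=C(C)C
F4 | step 5 | racemic 7-(methoxymethoxy)-2-(4-methoxyphenyl)-6-methyl-5-(3-methylbut-2-en-1-yloxy)-2,3-dihydro-4H-chromen-4-one | COc1ccc(C2CC(=O)c3c(OCC=C(C)C)c(C)c(OCOC)cc3O2)cc1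
F5 | step 5 | (2R,4R)-7-(methoxymethoxy)-2-(4-methoxyphenyl)-6-methyl-5-(3-methylbut-2-en-1-yloxy)-3,4-dihydro-2H-chromen-4-ol | COc1ccc([C@H]2C[C@@H](O)c3c(OCC=C(C)C)c(C)c(OCOC)cc3O2)cc1
F6 | step 6 | (2S)-5,7-dihydroxy-2-(4-methoxyphenyl)-6-methyl-2,3-dihydro-4H-chromen-4-one | COc1ccc([C@@H]2CC(=O)c3c(O)c(C)c(O)cc3O2)cc1
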